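**Plan**

- Retrosynthesis: O7 is unmasked last (Si–O). Ring C is cut at the C4–C4a acyl bond. Ring A is cut at C5–C6, C7–C8 and C5–C4a into a 3-alkoxycyclobutenone (O1, C8a, C8, C4a, C5) and a silyloxyalkyne (C6, C7). The O1–C8a enol ether bond and the pyran ring of the chromene on ring B are cut last.
- Enabling feature: ring A is hexasubstituted, with oxygen on C5, C7 and C8a alternating with carbon on C4a, C6 and C8. A 3-alkoxycyclobutenone and an ynol ether map onto exactly this pattern and leave C4a as the only ring CH.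
- Forward order: the chromene ring on ring B (steps 1–2), then ring A by benzannulation around the preformed chiral ether (step 9), then ring C by acylation at C4a (step 11).
- Stereochemistry: C2 is set by asymmetric transfer hydrogenation of a β-keto ester (step 4). Its C–O bond is never broken afterwards, so (S) is carried through by retention.
- Convergence: one silyloxyalkyne serves twice, as the source of the cyclobutenone and as the alkyne partner.

Key step: step 9

Remark: flavanone numbering is used throughout (O1, C2, C3, C4, C4a, C5–C8, C8a). Ketene is assumed to be supplied as a gas stream from an acetone-pyrolysis generator, and the silyloxyalkyne of step 5 is made in a quantity that serves steps 6 and 9.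

**Route**

Step 1
Reactants: 1 4-hydroxyacetophenone; 2 3-chloro-3-methylbut-1-yne
Product: 3 1-{4-[(2-methylbut-3-yn-2-yl)oxy]phenyl}ethanone
Conditions: K2CO3, KI, CuI (cat.), acetone, reflux
Reagents that add atoms: none
Why: Copper-assisted Williamson-type O-alkylation of the phenoxide with a tertiary propargylic chloride is the standard entry to aryl 1,1-dimethylpropargyl ethers.

Step 2
Reactants: 3 1-{4-[(2-methylbut-3-yn-2-yl)oxy]phenyl}ethanone
Product: 4 1-(2,2-dimethyl-2H-chromen-6-yl)ethanone
Conditions: N,N-diethylaniline, 190 °C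
Reagents that add atoms: none
Why: Aryl propargyl ether Claisen rearrangement, followed by a 1,5-hydrogen shift and oxa-6π electrocyclisation, closes the 2,2-dimethylchromene, and the two ortho positions are equivalent so only one product can form.

Step 3
Reactants: 4 1-(2,2-dimethyl-2H-chromen-6-yl)ethanone
Product: 5 methyl 3-(2,2-dimethyl-2H-chromen-6-yl)-3-oxopropanoate
Conditions: NaH, (MeO)2CO, THF, reflux; then cold 1 M HCl
Reagents that add atoms: dimethyl carbonate, COC(=O)OC
Why: Crossed Claisen condensation of the methyl ketone enolate with dimethyl carbonate is driven to completion by deprotonation of the β-keto ester formed.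

Step 4
Reactants: 5 methyl 3-(2,2-dimethyl-2H-chromen-6-yl)-3-oxopropanoate
Product: 6 methyl (3S)-3-(2,2-dimethyl-2H-chromen-6-yl)-3-hydroxypropanoate
Conditions: RuCl[(S,S)-TsDPEN](p-cymene) (1 mol %), HCO2H/Et3N (5:2), 40 °C
Reagents that add atoms: none
Why: Noyori-type asymmetric transfer hydrogenation of an aryl ketone, in which the (S,S)-diamine complex delivers hydride to the face that gives (S)-benzylic alcohols (aryl group held by the CH–π contact with the cymene ligand), sets the future C2 and leaves the chromene alkene and the ester untouched.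

Step 5
Reactants: 7 ethyl 4-methylpent-3-enoate
Product: 10 triisopropyl[(5-methylhex-4-en-1-yn-1-yl)oxy]silane, via lithium dibromoenolate 8 (not isolated), via lithium ynolate 9 (not isolated)
Conditions: CH2Br2, lithium 2,2,6,6-tetramethylpiperidide (2.2 equiv, from the amine and n-BuLi), THF, −78 °C; then 7; then n-BuLi, −78 °C → rt; then i-Pr3SiCl, −78 °C → rt
Reagents that add atoms: dibromomethane, BrCBr; triisopropylsilyl chloride, CC(C)[Si](Cl)(C(C)C)C(C)C
Why: Kowalski ester homologation, in which acylation of dibromomethyllithium gives enolate 8, bromine–lithium exchange triggers the carbenoid 1,2-shift to ynolate 9, and the bulky silyl chloride traps the ynolate on oxygen.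

Step 6
Reactants: 10 triisopropyl[(5-methylhex-4-en-1-yn-1-yl)oxy]silane
Product: 11 2-(3-methylbut-2-enyl)-3-(triisopropylsilyloxy)cyclobut-2-en-1-one
Conditions: ketene (gas, from acetone pyrolysis), CH2Cl2, 0 °C
Reagents that add atoms: ketene, C=C=O
Why: Ketene–ynol ether [2+2] cycloaddition, in which the nucleophilic prenyl-bearing alkyne carbon attacks the ketene carbonyl carbon, places the silyloxy group on C3 and the prenyl group on C2 of the cyclobutenone, while the trisubstituted alkene is inert to ketene.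

Step 7
Reactants: 11 2-(3-methylbut-2-enyl)-3-(triisopropylsilyloxy)cyclobut-2-en-1-one
Product: 12 3-hydroxy-2-(3-methylbut-2-enyl)cyclobut-2-en-1-one (enol form of 2-prenylcyclobutane-1,3-dione)
Conditions: 48% aq. HF, MeCN, 0 °C
Reagents that add atoms: none
Why: Fluoride-assisted cleavage of a vinylogous silyl ester, far more labile than a silyl ether, frees the enolised 1,3-dione without the strong mineral acid that could hydrate or cyclise the prenyl group.

Step 8
Reactants: 12 3-hydroxy-2-(3-methylbut-2-enyl)cyclobut-2-en-1-one; 6 methyl (3S)-3-(2,2-dimethyl-2H-chromen-6-yl)-3-hydroxypropanoate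
Product: 14 methyl (3S)-3-(2,2-dimethyl-2H-chromen-6-yl)-3-{[2-(3-methylbut-2-enyl)-3-oxocyclobut-1-en-1-yl]oxy}propanoate, via vinylogous acid chloride 13 (not isolated)
Conditions: (COCl)2, DMF (cat.), CH2Cl2, 0 °C; concentrate cold; then 6, 2,6-lutidine, DMAP (cat.), CH2Cl2, 0 °C → rt
Reagents that add atoms: none
Why: The enolised dione is turned into its β-chloroenone as cyclic 1,3-diones and squaric acid are, and the alcohol then displaces chloride by conjugate addition–elimination as in squarate ester formation, so the C–O bond of 6 is untouched and (S) is retained, while the symmetry of 12 allows only one chloride.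

Step 9
Reactants: 14 methyl (3S)-3-(2,2-dimethyl-2H-chromen-6-yl)-3-{[2-(3-methylbut-2-enyl)-3-oxocyclobut-1-en-1-yl]oxy}propanoate; 10 triisopropyl[(5-methylhex-4-en-1-yn-1-yl)oxy]silane
Product: 19 methyl (3S)-3-(2,2-dimethyl-2H-chromen-6-yl)-3-[5-hydroxy-2,4-bis(3-methylbut-2-enyl)-3-(triisopropylsilyloxy)phenoxy]propanoate, via vinylketene 15 (not isolated), via vinylcyclobutenone adduct 16 (not isolated), via dienylketene 17 (not isolated), via cyclohexadienone 18 (not isolated)
Conditions: 10 (1.5 equiv), toluene, 80 → 110 °C, sealed tube, argon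
Reagents that add atoms: none
Why: Danheiser-type cyclobutenone–alkyne benzannulation, a purely thermal pericyclic cascade: conrotatory 4π opening of 14 gives vinylketene 15, whose ketene C=C adds the silyloxyalkyne in a [2+2] cycloaddition to 16 (new bonds C5–C6 and C7–C8), a second 4π opening gives dienylketene 17, and 6π electrocyclisation followed by tautomerisation delivers phenol 19. The closest known reaction type is the benzannulation of cyclobutenones with trialkylsilyloxyalkynes to resorcinol monosilyl ethers, and oxygen-substituted cyclobutenones are known to undergo the same electrocyclic opening on heating. Ring A is closed in the disrotatory 6π electrocyclisation, which joins the ketene carbon C5 to the terminal methylene carbon C4a, so that C4a ends as the only CH of the ring. No stereocentre is created, and the C2 centre, a spectator outside the reacting π system, is expected to survive the neutral, aprotic heating. The one selectivity needed is the regiochemistry of the ketene–alkyne cycloaddition, and it is secured by the polarisation of the ynol ether: its prenyl-bearing β-carbon is the nucleophile and bonds to the electrophilic ketene carbon, which places the silyloxy carbon next to C8 and gives the alternating oxygen pattern. The alkyne is used in excess so that 15 is trapped by it and not by the product phenol.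

Step 10
Reactants: 19 methyl (3S)-3-(2,2-dimethyl-2H-chromen-6-yl)-3-[5-hydroxy-2,4-bis(3-methylbut-2-enyl)-3-(triisopropylsilyloxy)phenoxy]propanoate
Product: 20 (3S)-3-(2,2-dimethyl-2H-chromen-6-yl)-3-[5-hydroxy-2,4-bis(3-methylbut-2-enyl)-3-(triisopropylsilyloxy)phenoxy]propanoic acid
Conditions: LiOH, THF/MeOH/H2O, 0 °C → rt; then cold 0.5 M HCl to pH 3
Reagents that add atoms: lithium hydroxide, [Li+].[OH-]
Why: Saponification of an unhindered methyl ester, in which hydroxide attacks the ester carbonyl much faster than it enolises it, should avoid β-elimination of the aryloxy group, and the silyl ether flanked by two prenyl groups is shielded.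

Step 11
Reactants: 20 (3S)-3-(2,2-dimethyl-2H-chromen-6-yl)-3-[5-hydroxy-2,4-bis(3-methylbut-2-enyl)-3-(triisopropylsilyloxy)phenoxy]propanoic acid
Product: 22 (2S)-2-(2,2-dimethyl-2H-chromen-6-yl)-5-hydroxy-6,8-bis(3-methylbut-2-enyl)-7-(triisopropylsilyloxy)-2,3-dihydro-4H-chromen-4-one, via mixed trifluoroacetic anhydride 21 (not isolated)
Conditions: (CF3CO)2O, CH2Cl2, −20 → 0 °C; then aq. NaHCO3/MeOH
Reagents that add atoms: none
Why: Intramolecular Friedel–Crafts acylation through the mixed anhydride closes six-membered ring C without a Lewis acid, because C4a is the only unsubstituted ring carbon and lies ortho to two oxygens and para to the silyloxy group, while C2 is not involved and any transient trifluoroacetylation of the phenol is undone in the quench.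

Step 12
Reactants: 22 (2S)-2-(2,2-dimethyl-2H-chromen-6-yl)-5-hydroxy-6,8-bis(3-methylbut-2-enyl)-7-(triisopropylsilyloxy)-2,3-dihydro-4H-chromen-4-one
Product: 23 (2S)-2-(2,2-dimethyl-2H-chromen-6-yl)-5,7-dihydroxy-6,8-bis(3-methylbut-2-enyl)-2,3-dihydro-4H-chromen-4-one
Conditions: Bu4NF, AcOH (1:1), THF, 0 °C
Reagents that add atoms: none
Why: Buffered fluoride desilylation cleaves the aryl silyl ether, whose phenoxide is a good leaving group para to the C4 carbonyl, and the acetic acid keeps the medium from turning basic, which prevents chalcone ring opening (retro-oxa-Michael) and so racemisation at C2.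

**Compound list**

1 | 4-hydroxyacetophenone | CC(=O)c1ccc(O)cc1 | starting material
2 | 3-chloro-3-methylbut-1-yne | C#CC(C)(C)Cl | starting material
3 | 1-{4-[(2-methylbut-3-yn-2-yl)oxy]phenyl}ethanone | CC(=O)c1ccc(OC(C)(C)C#C)cc1 | intermediate
4 | 1-(2,2-dimethyl-2H-chromen-6-yl)ethanone | CC(=O)c1ccc2c(c1)C=CC(C)(C)O2 | intermediate
5 | methyl 3-(2,2-dimethyl-2H-chromen-6-yl)-3-oxopropanoate | COC(=O)CC(=O)c1ccc2c(c1)C=CC(C)(C)O2 | intermediate
6 | methyl (3S)-3-(2,2-dimethyl-2H-chromen-6-yl)-3-hydroxypropanoate | COC(=O)C[C@@H](c1ccc2c(c1)C=CC(C)(C)O2)O | intermediate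
7 | ethyl 4-methylpent-3-enoate | CCOC(=O)CC=C(C)C | starting material
8 | lithium 1,1-dibromo-5-methylhexa-1,4-dien-2-olate | [Li+].[O-]C(CC=C(C)C)=C(Br)Br | intermediate (not isolated)
9 | lithium 5-methylhex-4-en-1-yn-1-olate | [Li+].[O-]C#CCC=C(C)C | intermediate (not isolated)
10 | triisopropyl[(5-methylhex-4-en-1-yn-1-yl)oxy]silane | CC(C)=CCC#CO[Si](C(C)C)(C(C)C)C(C)C | intermediate
11 | 2-(3-methylbut-2-enyl)-3-(triisopropylsilyloxy)cyclobut-2-en-1-one | CC(C)=CCC1=C(O[Si](C(C)C)(C(C)C)C(C)C)CC1=O | intermediate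
12 | 3-hydroxy-2-(3-methylbut-2-enyl)cyclobut-2-en-1-one | CC(C)=CCC1=C(O)CC1=O | intermediate
13 | 3-chloro-2-(3-methylbut-2-enyl)cyclobut-2-en-1-one | CC(C)=CCC1=C(Cl)CC1=O | intermediate (not isolated)
14 | methyl (3S)-3-(2,2-dimethyl-2H-chromen-6-yl)-3-{[2-(3-methylbut-2-enyl)-3-oxocyclobut-1-en-1-yl]oxy}propanoate | COC(=O)C[C@@H](c1ccc2c(c1)C=CC(C)(C)O2)OC1=C(CC=C(C)C)C(=O)C1 | intermediate
15 | methyl (3S)-3-(2,2-dimethyl-2H-chromen-6-yl)-3-{[6-methyl-3-(oxomethylidene)hepta-1,5-dien-2-yl]oxy}propanoate (vinylketene) | COC(=O)C[C@@H](c1ccc2c(c1)C=CC(C)(C)O2)OC(=C)C(CC=C(C)C)=C=O | intermediate (not isolated)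
16 | methyl (3S)-3-({1-[1,3-bis(3-methylbut-2-enyl)-4-oxo-2-(triisopropylsilyloxy)cyclobut-2-en-1-yl]ethenyl}oxy)-3-(2,2-dimethyl-2H-chromen-6-yl)propanoate (configuration at the quaternary ring carbon not defined) | COC(=O)C[C@@H](c1ccc2c(c1)C=CC(C)(C)O2)OC(=C)C1(CC=C(C)C)C(=O)C(CC=C(C)C)=C1O[Si](C(C)C)(C(C)C)C(C)C | intermediate (not isolated)
17 | dienylketene from ring opening of 16: methyl (3S)-3-(2,2-dimethyl-2H-chromen-6-yl)-3-{[3,5-bis(3-methylbut-2-enyl)-6-oxo-4-(triisopropylsilyloxy)hexa-1,3,5-trien-2-yl]oxy}propanoate | COC(=O)C[C@@H](c1ccc2c(c1)C=CC(C)(C)O2)OC(=C)C(CC=C(C)C)=C(O[Si](C(C)C)(C(C)C)C(C)C)C(CC=C(C)C)=C=O | intermediate (not isolated)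
18 | methyl (3S)-3-{[2,4-bis(3-methylbut-2-enyl)-5-oxo-3-(triisopropylsilyloxy)cyclohexa-1,3-dien-1-yl]oxy}-3-(2,2-dimethyl-2H-chromen-6-yl)propanoate | COC(=O)C[C@@H](c1ccc2c(c1)C=CC(C)(C)O2)OC1=C(CC=C(C)C)C(O[Si](C(C)C)(C(C)C)C(C)C)=C(CC=C(C)C)C(=O)C1 | intermediate (not isolated)
19 | methyl (3S)-3-(2,2-dimethyl-2H-chromen-6-yl)-3-[5-hydroxy-2,4-bis(3-methylbut-2-enyl)-3-(triisopropylsilyloxy)phenoxy]propanoate | COC(=O)C[C@@H](c1ccc2c(c1)C=CC(C)(C)O2)Oc1cc(O)c(CC=C(C)C)c(O[Si](C(C)C)(C(C)C)C(C)C)c1CC=C(C)C | intermediate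
20 | (3S)-3-(2,2-dimethyl-2H-chromen-6-yl)-3-[5-hydroxy-2,4-bis(3-methylbut-2-enyl)-3-(triisopropylsilyloxy)phenoxy]propanoic acid | OC(=O)C[C@@H](c1ccc2c(c1)C=CC(C)(C)O2)Oc1cc(O)c(CC=C(C)C)c(O[Si](C(C)C)(C(C)C)C(C)C)c1CC=C(C)C | intermediate
21 | mixed anhydride of acid 20 with trifluoroacetic acid | O=C(C[C@@H](c1ccc2c(c1)C=CC(C)(C)O2)Oc1cc(O)c(CC=C(C)C)c(O[Si](C(C)C)(C(C)C)C(C)C)c1CC=C(C)C)OC(=O)C(F)(F)F | intermediate (not isolated)
22 | (2S)-2-(2,2-dimethyl-2H-chromen-6-yl)-5-hydroxy-6,8-bis(3-methylbut-2-enyl)-7-(triisopropylsilyloxy)-2,3-dihydro-4H-chromen-4-one | CC(C)=CCc1c(O[Si](C(C)C)(C(C)C)C(C)C)c(CC=C(C)C)c2c(c1O)C(=O)C[C@@H](c1ccc3c(c1)C=CC(C)(C)O3)O2 | intermediate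
23 | (2S)-2-(2,2-dimethyl-2H-chromen-6-yl)-5,7-dihydroxy-6,8-bis(3-methylbut-2-enyl)-2,3-dihydro-4H-chromen-4-one | CC(C)=CCc1c(O)c(CC=C(C)C)c2c(c1O)C(=O)C[C@@H](c1ccc3c(c1)C=CC(C)(C)O3)O2 | target

**Step count**

Total: 12 steps. Longest linear sequence: 9 steps (steps 1–4, then 8–12). The alkyne branch (steps 5–7) joins at step 8, and alkyne 10 re-enters at step 9.

**Steps most likely to fail, with fallbacks**

The three steps are given in route order; step 9 carries the highest risk.

Step 8. The chloroenone may be consumed by the amine base or by self-condensation faster than the hindered secondary alcohol adds, or the base may trigger β-elimination of the hydroxy ester. The fallback forms the same O1–C8a bond from the other side, by breaking the carbinol C–O bond with inversion. It sets out from 5 and 12 and returns at 14. Keto ester 5 is reduced under the conditions of step 4, but with RuCl[(R,R)-TsDPEN](p-cymene), to methyl (3R)-3-(2,2-dimethyl-2H-chromen-6-yl)-3-hydroxypropanoate F1. This alcohol is coupled with the acidic enol 12 under Mitsunobu conditions (PPh3, DIAD, THF, 0 °C), where O-alkylation of the vinylogous acid with inversion should give 14.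

Step 9. The oxygen donor on the cyclobutenone may slow the first ring opening, so that the temperature required instead brings about β-elimination or ionisation of the benzylic vinylogous ester and the side chain is lost before ring A forms. The fallback runs the same cascade without the fragile ether and attaches the side chain afterwards. It sets out from 11, 10 and 5 and returns at 19. Silyloxycyclobutenone 11 is heated with alkyne 10 (toluene, 80–110 °C) to give 2,4-bis(3-methylbut-2-enyl)-3,5-bis(triisopropylsilyloxy)phenol F2. The (R)-hydroxy ester F1 is made from 5 as in the fallback to step 8. Mitsunobu etherification of F2 with F1 (PPh3, DIAD, toluene, 0 °C) should proceed with inversion to methyl (3S)-3-[2,4-bis(3-methylbut-2-enyl)-3,5-bis(triisopropylsilyloxy)phenoxy]-3-(2,2-dimethyl-2H-chromen-6-yl)propanoate F3. One equivalent of Bu4NF/AcOH at low temperature is then expected to remove the silyl group that has only one ortho carbon substituent and so give 19.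

Step 11. Acid released during acyl activation may ionise the C2–O1 benzylic ether, which is activated by the para oxygen of ring B, eroding the stereocentre or cleaving the side chain; addition of the phenol to the neighbouring prenyl group is a lesser risk. The fallback closes ring C at the aldehyde oxidation level and replaces steps 10 and 11. It sets out from 19 and returns at 22. Reduction of 19 with i-Bu2AlH (toluene, −78 °C) should give (3S)-3-(2,2-dimethyl-2H-chromen-6-yl)-3-[5-hydroxy-2,4-bis(3-methylbut-2-enyl)-3-(triisopropylsilyloxy)phenoxy]propanal F4. Ortho-specific phenol–aldehyde hydroxyalkylation templated by PhB(OH)2 (cat. propionic acid, toluene, reflux with water removal) should bond C4a to the aldehyde carbon and give the cyclic 4,5-O-phenylboronate of (2S)-2-(2,2-dimethyl-2H-chromen-6-yl)-6,8-bis(3-methylbut-2-enyl)-7-(triisopropylsilyloxy)chromane-4,5-diol F5. Exchange with propane-1,3-diol frees (2S)-2-(2,2-dimethyl-2H-chromen-6-yl)-6,8-bis(3-methylbut-2-enyl)-7-(triisopropylsilyloxy)chromane-4,5-diol F6, of which either C4 epimer serves. Benzylic oxidation with MnO2 (CH2Cl2, rt) then gives 22.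

**Further compounds**

F1 | step 8 | methyl (3R)-3-(2,2-dimethyl-2H-chromen-6-yl)-3-hydroxypropanoate | COC(=O)C[C@H](c1ccc2c(c1)C=CC(C)(C)O2)O
F2 | step 9 | 2,4-bis(3-methylbut-2-enyl)-3,5-bis(triisopropylsilyloxy)phenol | Oc1cc(O[Si](C(C)C)(C(C)C)C(C)C)c(CC=C(C)C)c(O[Si](C(C)C)(C(C)C)C(C)C)c1CC=C(C)C
F3 | step 9 | methyl (3S)-3-[2,4-bis(3-methylbut-2-enyl)-3,5-bis(triisopropylsilyloxy)phenoxy]-3-(2,2-dimethyl-2H-chromen-6-yl)propanoate | COC(=O)C[C@@H](c1ccc2c(c1)C=CC(C)(C)O2)Oc1cc(O[Si](C(C)C)(C(C)C)C(C)C)c(CC=C(C)C)c(O[Si](C(C)C)(C(C)C)C(C)C)c1CC=C(C)C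
F4 | step 11 | (3S)-3-(2,2-dimethyl-2H-chromen-6-yl)-3-[5-hydroxy-2,4-bis(3-methylbut-2-enyl)-3-(triisopropylsilyloxy)phenoxy]propanal | O=CC[C@@H](c1ccc2c(c1)C=CC(C)(C)O2)Oc1cc(O)c(CC=C(C)C)c(O[Si](C(C)C)(C(C)C)C(C)C)c1CC=C(C)C
F5 | step 11 | cyclic 4,5-O-phenylboronate of (2S)-2-(2,2-dimethyl-2H-chromen-6-yl)-6,8-bis(3-methylbut-2-enyl)-7-(triisopropylsilyloxy)chromane-4,5-diol | CC(C)=CCc1c(O[Si](C(C)C)(C(C)C)C(C)C)c(CC=C(C)C)c2c(c1OB(c1ccccc1)O3)C3C[C@@H](c1ccc4c(c1)C=CC(C)(C)O4)O2
F6 | step 11 | (2S)-2-(2,2-dimethyl-2H-chromen-6-yl)-6,8-bis(3-methylbut-2-enyl)-7-(triisopropylsilyloxy)chromane-4,5-diol | CC(C)=CCc1c(O[Si](C(C)C)(C(C)C)C(C)C)c(CC=C(C)C)c2c(c1O)C(O)C[C@@H](c1ccc3c(c1)C=CC(C)(C)O3)O2
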